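The route cuts O1–C2 of the dihydrobenzofuran, the bond from the ring D oxygen to the benzylic carbon that bears syringyl ring C. C2 lies para to O4 of ring C (later the ether oxygen to C8′). While O4 is a free phenol, ring C can be oxidised to a p-quinone methide, which makes C2 electrophilic with O1 poised for five-membered closure. The precursor is an acyclic (S)-2,3-diarylpropan-1-ol with a plain CH2 at C2 and one stereocentre, C3. One operation turns C–H into C–O, closes the ring, sets C2 trans to C3 and returns the ring C phenol. From that phenol both erythro arylglycerol ethers grow by iterative anti-aldol reactions.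

Key step: step 11

Locants: ring A = guaiacyl ring (side chain C7, C8, C9). Ring B = middle syringyl ring (side chain C7′, C8′, C9′). Ring C = syringyl ring on C2. Ring D = benzo ring of the dihydrobenzofuran (O1, C2, C3, C3a, C7a).
Assumption: the magnesium enolates of the aryloxyacetyl imides react through the same chelated (Z)-enolate geometry as simple N-acyloxazolidinones.

Step 1
Reactants: 1 o-vanillin (2-hydroxy-3-methoxybenzaldehyde)
Product: 2 2-hydroxy-5-iodo-3-methoxybenzaldehyde
Conditions: NIS, TFA (cat.), MeCN, rt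
Reagents that add atoms: N-iodosuccinimide, O=C1CCC(=O)N1I
Why: Electrophilic aromatic iodination should go to the only strongly activated open position, para to the free OH and meta to CHO.

Step 2
Reactants: 2 2-hydroxy-5-iodo-3-methoxybenzaldehyde
Product: 3 5-iodo-3-methoxy-2-[(triisopropylsilyl)oxy]benzaldehyde
Conditions: TIPSCl, imidazole, DMF, rt
Reagents that add atoms: chlorotriisopropylsilane, CC(C)[Si](Cl)(C(C)C)C(C)C
Why: Silyl ether formation gives a hindered aryl TIPS ether that should survive amide bases and borohydride, resist O-to-O migration, and still fall to fluoride in the key step.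

Step 3
Reactants: 3 5-iodo-3-methoxy-2-[(triisopropylsilyl)oxy]benzaldehyde
Product: 5 2-{5-iodo-3-methoxy-2-[(triisopropylsilyl)oxy]phenyl}acetaldehyde, via enol ether 4 (not isolated)
Conditions: Ph3P(CH2OMe)Cl, NaN(SiMe3)2, THF, 0 °C; then 2 M HCl, THF, rt
Reagents that add atoms: (methoxymethyl)triphenylphosphonium chloride, COC[P+](c1ccccc1)(c1ccccc1)c1ccccc1.[Cl-]; water, O
Why: Wittig methoxymethylenation followed by acid hydrolysis of the enol ether is the standard one-carbon homologation of an aryl aldehyde, and the aryl TIPS ether tolerates brief dilute acid.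

Step 4
Reactants: 5 2-{5-iodo-3-methoxy-2-[(triisopropylsilyl)oxy]phenyl}acetaldehyde
Product: 6 2-{5-iodo-3-methoxy-2-[(triisopropylsilyl)oxy]phenyl}acetic acid
Conditions: NaClO2, NaH2PO4, 2-methyl-2-butene, t-BuOH/H2O, rt
Reagents that add atoms: sodium chlorite, [Na+].[O-]Cl=O
Why: Pinnick oxidation converts the aldehyde into the acid under buffered conditions, and the alkene scavenger keeps hypochlorite away from the electron-rich ring.

Step 5
Reactants: 6 2-{5-iodo-3-methoxy-2-[(triisopropylsilyl)oxy]phenyl}acetic acid; 7 (S)-4-benzyloxazolidin-2-one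
Product: 9 (S)-4-benzyl-3-(2-{5-iodo-3-methoxy-2-[(triisopropylsilyl)oxy]phenyl}acetyl)oxazolidin-2-one, via mixed anhydride 8 (not isolated)
Conditions: PivCl, Et3N, THF, −20 °C; then 7, LiCl, −20 °C → rt
Reagents that add atoms: pivaloyl chloride, CC(C)(C)C(=O)Cl (its acyl group is carried only by intermediate 8)
Why: N-acylation of the auxiliary through the mixed pivalic anhydride should occur at the less hindered arylacetyl carbonyl under LiCl/Et3N activation.

Step 6
Reactants: 10 syringaldehyde (4-hydroxy-3,5-dimethoxybenzaldehyde)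
Product: 11 4-formyl-2,6-dimethoxyphenyl pivalate
Conditions: PivCl, Et3N, DMAP (cat.), CH2Cl2, 0 °C → rt
Reagents that add atoms: pivaloyl chloride, CC(C)(C)C(=O)Cl
Why: Phenol acylation gives a hindered aryl ester with no α-hydrogens that enolates should ignore but excess LiBH4 removes, and 11 serves twice, as the source of ring C and as ring B.

Step 7
Reactants: 11 4-formyl-2,6-dimethoxyphenyl pivalate
Product: 12 4-(hydroxymethyl)-2,6-dimethoxyphenyl pivalate
Conditions: NaBH4, THF/MeOH, 0 °C
Reagents that add atoms: none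
Why: Borohydride reduction of the aldehyde is fast at 0 °C, where the hindered pivalate should stay intact.

Step 8
Reactants: 12 4-(hydroxymethyl)-2,6-dimethoxyphenyl pivalate
Product: 13 4-(bromomethyl)-2,6-dimethoxyphenyl pivalate
Conditions: PBr3, CH2Cl2, 0 °C
Reagents that add atoms: phosphorus tribromide, BrP(Br)Br
Why: Bromination of a benzylic alcohol through its phosphite ester (SN2), with the acylated para oxygen keeping the bromide stable enough to handle.

Step 9
Reactants: 9 (S)-4-benzyl-3-(2-{5-iodo-3-methoxy-2-[(triisopropylsilyl)oxy]phenyl}acetyl)oxazolidin-2-one; 13 4-(bromomethyl)-2,6-dimethoxyphenyl pivalate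
Product: 14 (S)-4-benzyl-3-[(2S)-3-[3,5-dimethoxy-4-(pivaloyloxy)phenyl]-2-{5-iodo-3-methoxy-2-[(triisopropylsilyl)oxy]phenyl}propanoyl]oxazolidin-2-one
Conditions: NaN(SiMe3)2, THF, −78 °C; then 13, −78 → −30 °C
Reagents that add atoms: none
Why: In this Evans asymmetric alkylation the chelated (Z)-sodium enolate is shielded on one face by the benzyl group, so the benzylic bromide should enter from the other face and set the future C3 as (S).

Step 10
Reactants: 14 (S)-4-benzyl-3-[(2S)-3-[3,5-dimethoxy-4-(pivaloyloxy)phenyl]-2-{5-iodo-3-methoxy-2-[(triisopropylsilyl)oxy]phenyl}propanoyl]oxazolidin-2-one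
Product: 15 4-[(2S)-3-hydroxy-2-{5-iodo-3-methoxy-2-[(triisopropylsilyl)oxy]phenyl}propyl]-2,6-dimethoxyphenol
Conditions: LiBH4 (excess), MeOH, THF, 0 °C → rt
Reagents that add atoms: none
Why: Reductive removal of the auxiliary with LiBH4 gives the primary alcohol without epimerising C3, and the activated aryl pivalate should be cleaved reductively in the same flask, so only ring C carries a free phenol.

Step 11
Reactants: 15 4-[(2S)-3-hydroxy-2-{5-iodo-3-methoxy-2-[(triisopropylsilyl)oxy]phenyl}propyl]-2,6-dimethoxyphenol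
Product: 17 4-[(2R,3S)-3-(hydroxymethyl)-5-iodo-7-methoxy-2,3-dihydro-1-benzofuran-2-yl]-2,6-dimethoxyphenol, via p-quinone methide 16 (not isolated)
Conditions: Ag2O, CH2Cl2, rt, dark; filter (Celite); then TBAF, AcOH, THF, −20 °C → rt
Reagents that add atoms: none
Why: Ag2O removes two electrons and two protons from the only free phenol (ring C) and should give, by way of the blocked phenoxyl radical, the symmetric 2,6-dimethoxy-p-quinone methide 16, in which the former CH2 (C2) is the acceptor terminus; once the oxidant is filtered off, buffered fluoride unmasks the ring D oxygen, which adds to C2 and rearomatises ring C. The closest known reaction types are the Ag2O oxidation of 4-alkyl-2,6-dimethoxyphenols to p-quinone methides with subsequent intramolecular capture, and the phenol-to-quinone-methide closure that ends biomimetic 8–5′ couplings. The dihydrofuran ring closes in the 5-exo-trig mode (oxa-1,6-addition: O1, C7a, C3a, C3 and C2 lie in the ring, and the C2=C1 bond to ring C lies outside it). C2 is controlled by C3: allylic 1,3-strain holds C3–H in the plane of the quinone methide, so O1 reaches the face that places ring C trans to CH2OH, and because the product phenol can reopen to 16 the trans isomer is also the thermodynamic sink. The step needs oxidation of ring C alone and no second oxidation, which is secured because ring D is silylated and carries iodine para to its oxygen while Ag2O is present, because the product never meets the oxidant, and because 4-exo capture by the CH2OH group cannot compete.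

Step 12
Reactants: 7 (S)-4-benzyloxazolidin-2-one
Product: 18 (S)-4-benzyl-3-(2-bromoacetyl)oxazolidin-2-one
Conditions: n-BuLi, THF, −78 °C; then BrCH2COBr, −78 → 0 °C
Reagents that add atoms: bromoacetyl bromide, O=C(Br)CBr
Why: N-acylation of the lithiated oxazolidinone should occur at the acyl bromide, which is far more electrophilic than the alkyl bromide.

Step 13
Reactants: 17 4-[(2R,3S)-3-(hydroxymethyl)-5-iodo-7-methoxy-2,3-dihydro-1-benzofuran-2-yl]-2,6-dimethoxyphenol; 18 (S)-4-benzyl-3-(2-bromoacetyl)oxazolidin-2-one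
Product: 19 (S)-4-benzyl-3-(2-{4-[(2R,3S)-3-(hydroxymethyl)-5-iodo-7-methoxy-2,3-dihydro-1-benzofuran-2-yl]-2,6-dimethoxyphenoxy}acetyl)oxazolidin-2-one
Conditions: K2CO3, acetone, rt
Reagents that add atoms: none
Why: In this Williamson ether synthesis only the phenol is ionised by K2CO3 and the primary α-bromo imide is a very reactive SN2 partner, so the hindered phenoxide should be alkylated while CH2OH stays free and no stereocentre is touched.

Step 14
Reactants: 19 ring C aryloxyacetyl imide; 11 4-formyl-2,6-dimethoxyphenyl pivalate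
Product: 20 anti-aldol adduct as bis-TMS ether: (S)-4-benzyl-3-[(2R,3R)-3-[3,5-dimethoxy-4-(pivaloyloxy)phenyl]-3-(trimethylsilyloxy)-2-(ring C aryloxy)propanoyl]oxazolidin-2-one, with the CH2OH on C3 of the dihydrobenzofuran as its TMS ether
Conditions: MgCl2 (substoichiometric), Et3N, TMSCl (excess), EtOAc, rt
Reagents that add atoms: chlorotrimethylsilane, C[Si](C)(C)Cl
Why: In this magnesium-halide-catalysed anti-aldol reaction of an N-acyloxazolidinone, the chelated (Z)-magnesium enolate should be attacked on the face away from the benzyl group through a boat-like transition state, which sets C8′ and C7′ in the anti (erythro) relation, while TMSCl traps the aldolate for turnover and silylates the free CH2OH in the same flask.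

Step 15
Reactants: 20 anti-aldol adduct (bis-TMS ether)
Product: 21 (1R,2S)-1-(4-hydroxy-3,5-dimethoxyphenyl)-2-{4-[(2R,3S)-3-(hydroxymethyl)-5-iodo-7-methoxy-2,3-dihydro-1-benzofuran-2-yl]-2,6-dimethoxyphenoxy}propane-1,3-diol (erythro, 7′R,8′S)
Conditions: LiBH4 (excess), MeOH, THF, 0 °C → rt; aq. citric acid work-up
Reagents that add atoms: none
Why: Reductive removal of the auxiliary turns the imide carbonyl into C9′H2OH without touching C8′ (the silyl ether blocks retro-aldol), the aryl pivalate is cleaved reductively, and the TMS ethers are lost by methanolysis in the same medium, which bares the ring B phenol for the next cycle.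

Step 16
Reactants: 21 erythro triol with free ring B phenol; 18 (S)-4-benzyl-3-(2-bromoacetyl)oxazolidin-2-one
Product: 22 ring B aryloxyacetyl imide: 21 with its phenolic oxygen carrying CH2C(=O)-[(S)-4-benzyl-2-oxooxazolidin-3-yl]
Conditions: K2CO3, acetone, rt
Reagents that add atoms: none
Why: This Williamson ether synthesis works as in step 13, since the single phenol is the only group ionised and the three alcohols remain untouched.

Step 17
Reactants: 22 ring B aryloxyacetyl imide; 23 vanillin acetate (4-formyl-2-methoxyphenyl acetate)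
Product: 24 second anti-aldol adduct as tetrakis-TMS ether: (2R,3R)-3-(4-acetoxy-3-methoxyphenyl)-3-(trimethylsilyloxy)-2-(ring B aryloxy)propanoyl imide of (S)-4-benzyloxazolidin-2-one, with the oxygens on C7′ and C9′ and the CH2OH on C3 as TMS ethers
Conditions: TMSCl (excess), Et3N, EtOAc, rt; then MgCl2, 23, rt
Reagents that add atoms: chlorotrimethylsilane, C[Si](C)(C)Cl
Why: This is the same magnesium-halide-catalysed anti-aldol reaction as in step 14, where the auxiliary face and the boat-like transition state should set C8 and C7 anti (erythro), the remote stereocentres have no say, and the three alcohols are masked as TMS ethers in the flask beforehand.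

Step 18
Reactants: 24 second anti-aldol adduct (tetrakis-TMS ether)
Product: 25 5-iodo analogue of the target (all six stereocentres in place, iodine on ring D where the propenal chain will stand)
Conditions: LiBH4 (excess), MeOH, THF, 0 °C → rt; aq. citric acid work-up
Reagents that add atoms: none
Why: Reductive removal of the auxiliary as in step 15 gives C9H2OH, the aryl acetate is cleaved to the ring A phenol, and all TMS ethers fall by methanolysis, with no stereocentre affected.

Step 19
Reactants: 25 5-iodo analogue of the target; 26 acrolein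
Product: 27 target CNP0192639.1
Conditions: Pd(OAc)2 (cat.), n-Bu4NCl, NaHCO3, DMF, 50 °C
Reagents that add atoms: none
Why: In this Heck reaction under ligand-free phase-transfer conditions, the aryl iodide should add oxidatively to zerovalent palladium at mild temperature, syn insertion and syn β-hydride elimination give the (E)-enal, and the weak base leaves the phenol and the benzylic alcohols alone.

Compound list
1 | o-vanillin (2-hydroxy-3-methoxybenzaldehyde) | COc1cccc(C=O)c1O | starting material
2 | 2-hydroxy-5-iodo-3-methoxybenzaldehyde | COc1cc(I)cc(C=O)c1O | intermediate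
3 | 5-iodo-3-methoxy-2-[(triisopropylsilyl)oxy]benzaldehyde | COc1cc(I)cc(C=O)c1O[Si](C(C)C)(C(C)C)C(C)C | intermediate
4 | [4-iodo-2-methoxy-6-(2-methoxyethenyl)phenoxy]triisopropylsilane (E/Z enol ether) | COC=Cc1cc(I)cc(OC)c1O[Si](C(C)C)(C(C)C)C(C)C | intermediate
5 | 2-{5-iodo-3-methoxy-2-[(triisopropylsilyl)oxy]phenyl}acetaldehyde | COc1cc(I)cc(CC=O)c1O[Si](C(C)C)(C(C)C)C(C)C | intermediate
6 | 2-{5-iodo-3-methoxy-2-[(triisopropylsilyl)oxy]phenyl}acetic acid | COc1cc(I)cc(CC(=O)O)c1O[Si](C(C)C)(C(C)C)C(C)C | intermediate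
7 | (S)-4-benzyloxazolidin-2-one | O=C1N[C@@H](Cc2ccccc2)CO1 | starting material
8 | mixed pivalic anhydride of acid 6 | COc1cc(I)cc(CC(=O)OC(=O)C(C)(C)C)c1O[Si](C(C)C)(C(C)C)C(C)C | intermediate
9 | (S)-4-benzyl-3-(2-{5-iodo-3-methoxy-2-[(triisopropylsilyl)oxy]phenyl}acetyl)oxazolidin-2-one | COc1cc(I)cc(CC(=O)N2[C@@H](Cc3ccccc3)COC2=O)c1O[Si](C(C)C)(C(C)C)C(C)C | intermediate
10 | syringaldehyde | COc1cc(C=O)cc(OC)c1O | starting material
11 | 4-formyl-2,6-dimethoxyphenyl pivalate | COc1cc(C=O)cc(OC)c1OC(=O)C(C)(C)C | intermediate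
12 | 4-(hydroxymethyl)-2,6-dimethoxyphenyl pivalate | COc1cc(CO)cc(OC)c1OC(=O)C(C)(C)C | intermediate
13 | 4-(bromomethyl)-2,6-dimethoxyphenyl pivalate | COc1cc(CBr)cc(OC)c1OC(=O)C(C)(C)C | intermediate
14 | (2S)-benzylated imide | COc1cc(I)cc([C@H](Cc2cc(OC)c(OC(=O)C(C)(C)C)c(OC)c2)C(=O)N2[C@@H](Cc3ccccc3)COC2=O)c1O[Si](C(C)C)(C(C)C)C(C)C | intermediate
15 | 4-[(2S)-3-hydroxy-2-{5-iodo-3-methoxy-2-[(triisopropylsilyl)oxy]phenyl}propyl]-2,6-dimethoxyphenol | COc1cc(I)cc([C@H](Cc2cc(OC)c(O)c(OC)c2)CO)c1O[Si](C(C)C)(C(C)C)C(C)C | intermediate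
16 | 4-[(2S)-3-hydroxy-2-{5-iodo-3-methoxy-2-[(triisopropylsilyl)oxy]phenyl}propylidene]-2,6-dimethoxycyclohexa-2,5-dien-1-one (p-quinone methide) | COc1cc(I)cc([C@H](C=C2C=C(OC)C(=O)C(OC)=C2)CO)c1O[Si](C(C)C)(C(C)C)C(C)C | intermediate
17 | 4-[(2R,3S)-3-(hydroxymethyl)-5-iodo-7-methoxy-2,3-dihydro-1-benzofuran-2-yl]-2,6-dimethoxyphenol | COc1cc([C@@H]2Oc3c(OC)cc(I)cc3[C@H]2CO)cc(OC)c1O | intermediate
18 | (S)-4-benzyl-3-(2-bromoacetyl)oxazolidin-2-one | O=C(CBr)N1[C@@H](Cc2ccccc2)COC1=O | intermediate
19 | ring C aryloxyacetyl imide | COc1cc([C@@H]2Oc3c(OC)cc(I)cc3[C@H]2CO)cc(OC)c1OCC(=O)N1[C@@H](Cc2ccccc2)COC1=O | intermediate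
20 | first anti-aldol adduct, bis-TMS ether (acyl chain 2R,3R) | COc1cc([C@@H](O[Si](C)(C)C)[C@H](C(=O)N2[C@@H](Cc3ccccc3)COC2=O)Oc2c(OC)cc([C@@H]3Oc4c(OC)cc(I)cc4[C@H]3CO[Si](C)(C)C)cc2OC)cc(OC)c1OC(=O)C(C)(C)C | intermediate
21 | erythro (7′R,8′S) triol with free ring B phenol | COc1cc([C@@H](O)[C@H](CO)Oc2c(OC)cc([C@@H]3Oc4c(OC)cc(I)cc4[C@H]3CO)cc2OC)cc(OC)c1O | intermediate
22 | ring B aryloxyacetyl imide | COc1cc([C@@H](O)[C@H](CO)Oc2c(OC)cc([C@@H]3Oc4c(OC)cc(I)cc4[C@H]3CO)cc2OC)cc(OC)c1OCC(=O)N1[C@@H](Cc2ccccc2)COC1=O | intermediate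
23 | vanillin acetate (4-formyl-2-methoxyphenyl acetate) | COc1cc(C=O)ccc1OC(C)=O | starting material
24 | second anti-aldol adduct, tetrakis-TMS ether (acyl chain 2R,3R) | COc1cc([C@@H](O[Si](C)(C)C)[C@H](C(=O)N2[C@@H](Cc3ccccc3)COC2=O)Oc2c(OC)cc([C@@H](O[Si](C)(C)C)[C@H](CO[Si](C)(C)C)Oc3c(OC)cc([C@@H]4Oc5c(OC)cc(I)cc5[C@H]4CO[Si](C)(C)C)cc3OC)cc2OC)ccc1OC(C)=O | intermediate
25 | 5-iodo analogue of the target | COc1cc([C@@H](O)[C@H](CO)Oc2c(OC)cc([C@@H](O)[C@H](CO)Oc3c(OC)cc([C@@H]4Oc5c(OC)cc(I)cc5[C@H]4CO)cc3OC)cc2OC)ccc1O | intermediate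
26 | acrolein | C=CC=O | starting material
27 | CNP0192639.1 | COc1cc([C@@H](O)[C@H](CO)Oc2c(OC)cc([C@@H](O)[C@H](CO)Oc3c(OC)cc([C@@H]4Oc5c(OC)cc(/C=C/C=O)cc5[C@H]4CO)cc3OC)cc2OC)ccc1O | target

Total step count: 19. Longest linear sequence: 15 steps (steps 1–5, 9–11 and 13–19).

Steps most likely to fail

1. Step 11 (key step).
- What may go wrong: the quinone methide may tautomerise to the conjugated styrene with loss of the C3 configuration. It may oligomerise before the ring D oxygen is released. The silyl group may also migrate to the primary alcohol.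
- Fallback (sets out from 9 together with 11, comes back at 17): C2 is brought in already oxygenated, so neither an oxidation nor a free-standing quinone methide is needed. The MgCl2/Et3N/TMSCl aldol reaction of 9 with 11 should use the same enolate face as the benzylation and give the silylated aldol adduct F1. LiBH4/MeOH in THF then removes the auxiliary, pivalate and TMS to give the 1,3-diol F2. TBAF/AcOH frees the ring D phenol to give the triol bisphenol F3. Catalytic PPTS in CH2Cl2 ionises the p-hydroxybenzylic alcohol, and the neighbouring phenol closes the ring at once under thermodynamic trans control. The carbinol configuration is erased and only C3 counts, which gives 17.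

2. Step 14.
- What may go wrong: the anti/syn selectivity may erode because the aryloxy and methoxy oxygens compete for magnesium. Turnover may also be slow with the polyoxygenated substrate.
- Fallback (sets out from 20, comes back at 21): C7′ is erased and reset by substrate control. The crude aldol product is reduced as in step 15, which gives 21 together with its C7′ epimer, the threo triol F4. DDQ in dioxane at rt oxidises the p-hydroxybenzylic carbinol of both epimers to the single α-aryloxy ketone F5, in which only the auxiliary-derived C8′ remains in the ring B side chain. Chelation-controlled reduction with Zn(BH4)2 in Et2O at −30 °C follows. This is the known erythro-selective reduction of α-(2,6-dimethoxyphenoxy)-β-hydroxypropiophenones, and it returns 21.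

3. Step 19.
- What may go wrong: acrolein may polymerise or add conjugatively to the phenol and alcohols under base. The ligand-free catalyst may also be deactivated by the unprotected polyol.
- Fallback (sets out from 25, comes back at 27): a base-free Stille coupling of 25 with (E)-3-(tributylstannyl)prop-2-enal (Pd2(dba)3, AsPh3, CuI, DMF, rt → 40 °C) delivers the preformed (E)-enal unit directly. It makes no new compound (F0).

Further compounds
F1 | step 11 | (S)-4-benzyl-3-[(2R,3S)-3-[3,5-dimethoxy-4-(pivaloyloxy)phenyl]-2-{5-iodo-3-methoxy-2-[(triisopropylsilyl)oxy]phenyl}-3-(trimethylsilyloxy)propanoyl]oxazolidin-2-one | COc1cc(I)cc([C@H]([C@H](O[Si](C)(C)C)c2cc(OC)c(OC(=O)C(C)(C)C)c(OC)c2)C(=O)N2[C@@H](Cc3ccccc3)COC2=O)c1O[Si](C(C)C)(C(C)C)C(C)C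
F2 | step 11 | (1S,2S)-1-(4-hydroxy-3,5-dimethoxyphenyl)-2-{5-iodo-3-methoxy-2-[(triisopropylsilyl)oxy]phenyl}propane-1,3-diol | COc1cc(I)cc([C@H]([C@H](O)c2cc(OC)c(O)c(OC)c2)CO)c1O[Si](C(C)C)(C(C)C)C(C)C
F3 | step 11 | (1S,2S)-1-(4-hydroxy-3,5-dimethoxyphenyl)-2-(2-hydroxy-5-iodo-3-methoxyphenyl)propane-1,3-diol | COc1cc(I)cc([C@H]([C@H](O)c2cc(OC)c(O)c(OC)c2)CO)c1O
F4 | step 14 | threo (7′S,8′S) epimer of 21 | COc1cc([C@H](O)[C@H](CO)Oc2c(OC)cc([C@@H]3Oc4c(OC)cc(I)cc4[C@H]3CO)cc2OC)cc(OC)c1O
F5 | step 14 | (2S)-3-hydroxy-1-(4-hydroxy-3,5-dimethoxyphenyl)-2-{4-[(2R,3S)-3-(hydroxymethyl)-5-iodo-7-methoxy-2,3-dihydro-1-benzofuran-2-yl]-2,6-dimethoxyphenoxy}propan-1-one | COc1cc(C(=O)[C@H](CO)Oc2c(OC)cc([C@@H]3Oc4c(OC)cc(I)cc4[C@H]3CO)cc2OC)cc(OC)c1O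
F0 | step 19 | none | none
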